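**Retrosynthetic overview**

- The strategy rests on one feature of ring A: the ring oxygen O1 and the acyl carbon C4 sit on the neighbouring carbons C8a and C4a, so an aryne across C4a–C8a can take up both at once.
- Ring C is opened at O1–C2 (6-endo oxa-Michael) to the 2-hydroxyaryl ynone 17. Ynone 17 is cut at O1–C8a and C4–C4a into the ring A aryne 16 and the ring B arylpropiolic acid 14 (aryne insertion into the acyl C–O bond).
- Aryne precursor 9 (C8a–SiMe3, C4a–OTf, C5–OTs, C7–OBn, C8–OMe) comes from 2,4-dihydroxy-5-methoxybenzaldehyde in five steps. Acid 14 comes from 2-hydroxy-4,5-dimethoxybenzaldehyde by Corey–Fuchs homologation and carboxylation.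
- Rings A and B are bought. Ring C is the only ring formed (step 10), followed by tosylate cleavage and hydrogenolysis.

Key step: step 9

Remark: flavone numbering (O1, C2–C4, C4a, C5–C8, C8a) is used for ring A throughout, and 2,4-dihydroxy-5-methoxybenzaldehyde is taken as a catalogue compound.
Remark: the silyl group is placed on C8a and the triflate on C4a. The reverse arrangement would give the same aryne, but its silicon would lie between two sulfonate leaving groups and its preparation would pass through an aryllithium ortho to the tosylate; neither problem arises in the arrangement chosen.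

**Step 1**
Reactants: 1 2,4-dihydroxy-5-methoxybenzaldehyde
Product: 2 4-(benzyloxy)-2-hydroxy-5-methoxybenzaldehyde
Conditions: BnBr (1.1 equiv), CsHCO3 (1.5 equiv), MeCN, 80 °C
Reagents that add atoms: benzyl bromide, BrCc1ccccc1
Why: Williamson etherification in which the mild hydrogencarbonate base should alkylate only the 4-OH, because the 2-OH is hydrogen-bonded to the aldehyde and less acidic.

**Step 2**
Reactants: 2 4-(benzyloxy)-2-hydroxy-5-methoxybenzaldehyde
Product: 3 5-(benzyloxy)-2-formyl-4-methoxyphenyl 4-methylbenzenesulfonate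
Conditions: TsCl (1.2 equiv), Et3N, DMAP (cat.), CH2Cl2, 0 °C → rt
Reagents that add atoms: 4-toluenesulfonyl chloride, Cc1ccc(cc1)S(Cl)(=O)=O
Why: DMAP-catalysed sulfonylation of the remaining chelated phenol puts the σ-acceptor on the future C5 oxygen.

**Step 3**
Reactants: 3 5-(benzyloxy)-2-formyl-4-methoxyphenyl 4-methylbenzenesulfonate
Product: 5 5-(benzyloxy)-2-hydroxy-4-methoxyphenyl 4-methylbenzenesulfonate, via aryl formate 4 (not isolated)
Conditions: mCPBA (1.5 equiv), CH2Cl2, 0 °C → rt; then Et3N (cat.), MeOH, rt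
Reagents that add atoms: 3-chloroperoxybenzoic acid, OOC(=O)c1cccc(Cl)c1
Why: Baeyer–Villiger oxidation in which the aryl group, made migration-prone by the para benzyloxy group, shifts to oxygen, and the labile aryl formate is methanolysed under conditions that should leave the aryl tosylate untouched.

**Step 4**
Reactants: 5 5-(benzyloxy)-2-hydroxy-4-methoxyphenyl 4-methylbenzenesulfonate
Product: 6 5-(benzyloxy)-3-bromo-2-hydroxy-4-methoxyphenyl 4-methylbenzenesulfonate
Conditions: NBS (1.05 equiv), MeCN, −10 °C → 0 °C, dark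
Reagents that add atoms: N-bromosuccinimide, O=C1CCC(=O)N1Br
Why: Electrophilic aromatic bromination should go to the CH that is ortho to both the free hydroxyl and the methoxy group (future C8a), which is far more activated and less hindered than the CH between the tosyloxy and benzyloxy groups.

**Step 5**
Reactants: 6 5-(benzyloxy)-3-bromo-2-hydroxy-4-methoxyphenyl 4-methylbenzenesulfonate
Product: 9 4-(benzyloxy)-3-methoxy-6-(tosyloxy)-2-(trimethylsilyl)phenyl trifluoromethanesulfonate, via silyl ether 7 (not isolated), via lithium phenoxide 8 (not isolated)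
Conditions: HMDS (neat), 80 °C, then evaporation; n-BuLi (1.05 equiv), THF, −100 °C → −78 °C; Tf2O (1.2 equiv), −78 °C → rt
Reagents that add atoms: hexamethyldisilazane, C[Si](C)(C)N[Si](C)(C)C; trifluoromethanesulfonic anhydride, FC(F)(F)S(=O)(=O)OS(=O)(=O)C(F)(F)F
Why: O-silylation, bromine–lithium exchange, retro-Brook 1,3-shift of silicon from oxygen to carbon and O-triflation of the phenoxide is the standard one-pot route to ortho-silylaryl triflates, and the aryllithium is para (not ortho) to the tosylate, so it cannot eliminate it.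

**Step 6**
Reactants: 10 2-hydroxy-4,5-dimethoxybenzaldehyde
Product: 11 2-(benzyloxy)-4,5-dimethoxybenzaldehyde
Conditions: BnBr (1.2 equiv), K2CO3, DMF, rt
Reagents that add atoms: benzyl bromide, BrCc1ccccc1
Why: Williamson etherification of the only phenol protects the future 2'-OH as a benzyl ether that tolerates butyllithium.

**Step 7**
Reactants: 11 2-(benzyloxy)-4,5-dimethoxybenzaldehyde
Product: 12 1-(benzyloxy)-2-(2,2-dibromoethenyl)-4,5-dimethoxybenzene
Conditions: CBr4 (2 equiv), PPh3 (4 equiv), CH2Cl2, 0 °C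
Reagents that add atoms: carbon tetrabromide, BrC(Br)(Br)Br
Why: First stage of the Corey–Fuchs reaction, a Wittig-type dibromo-olefination of the aldehyde with the ylide formed from PPh3 and CBr4.

**Step 8**
Reactants: 12 1-(benzyloxy)-2-(2,2-dibromoethenyl)-4,5-dimethoxybenzene
Product: 14 3-[2-(benzyloxy)-4,5-dimethoxyphenyl]prop-2-ynoic acid, via lithium acetylide 13 (not isolated)
Conditions: n-BuLi (2.2 equiv), THF, −78 °C → 0 °C; CO2 (g), −78 °C → rt; 1 M HCl
Reagents that add atoms: carbon dioxide, O=C=O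
Why: Second stage of the Corey–Fuchs reaction (bromine–lithium exchange, Fritsch–Buttenberg–Wiechell rearrangement and deprotonation to the lithium acetylide), followed by carboxylation of the acetylide with CO2.

**Step 9**
Reactants: 9 4-(benzyloxy)-3-methoxy-6-(tosyloxy)-2-(trimethylsilyl)phenyl trifluoromethanesulfonate; 14 3-[2-(benzyloxy)-4,5-dimethoxyphenyl]prop-2-ynoic acid
Product: 17 1-[4-(benzyloxy)-2-hydroxy-3-methoxy-6-(tosyloxy)phenyl]-3-[2-(benzyloxy)-4,5-dimethoxyphenyl]prop-2-yn-1-one, via caesium carboxylate 15 (not isolated), via aryne 16 (not isolated)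
Conditions: 14 (1.3 equiv), Cs2CO3 (0.65 equiv), MeOH, rt, then evaporation and drying; 9 (1.0 equiv), CsF (2.5 equiv), 18-crown-6 (1 equiv), 4 Å molecular sieves, THF, 60 °C; cold 1 M HCl
Reagents that add atoms: none
Why: Fluoride attacks the silicon on C8a and triflate leaves from C4a, so only the C4a–C8a aryne 16 can form; a carboxylate oxygen of 15 adds to C8a, the aryl anion left on C4a attacks the ester carbonyl through a four-membered alkoxide, and this opens to the ortho-acyl phenoxide, a net insertion of the aryne into the acyl C–O bond that forms O1–C8a and C4–C4a. The closest known reaction is the fluoride-induced insertion of arynes into the C–O bond of carboxylic acids, which gives ortho-hydroxyaryl ketones. No ring is closed (the four-membered ring is only passed through) and no stereocentre is formed. The step needs regiocontrol: in an oxygen-substituted aryne the nucleophile goes to the carbon remote from the σ-acceptor so that the charge ends up next to it, and here the C5 tosylate, a stronger acceptor and a larger group than the C8 methoxy, should send the oxygen to C8a. It also needs the acyl shift to outrun protonation of the aryl anion and loss of CO2 from the propiolate, which is why the acid is used as its dry caesium salt in aprotic THF and the crown ether lets the aryne form at 60 °C. A cold acidic quench keeps the 2-hydroxyaryl ynone open for step 10.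

**Step 10**
Reactants: 17 1-[4-(benzyloxy)-2-hydroxy-3-methoxy-6-(tosyloxy)phenyl]-3-[2-(benzyloxy)-4,5-dimethoxyphenyl]prop-2-yn-1-one
Product: 19 7-(benzyloxy)-2-[2-(benzyloxy)-4,5-dimethoxyphenyl]-8-methoxy-4-oxo-4H-chromen-5-yl 4-methylbenzenesulfonate, via enaminone 18 (not isolated)
Conditions: Et2NH (5 equiv), EtOH, rt → 78 °C
Reagents that add atoms: none
Why: Conjugate addition of the secondary amine to the ynone gives a β-amino enone, and addition–elimination by the C8a phenol at the β-carbon (6-endo) releases the amine and closes the 4-pyranone, a path that excludes the 5-exo aurone mode while the tosylate keeps the C5 oxygen from competing.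

**Step 11**
Reactants: 19 7-(benzyloxy)-2-[2-(benzyloxy)-4,5-dimethoxyphenyl]-8-methoxy-4-oxo-4H-chromen-5-yl 4-methylbenzenesulfonate
Product: 20 7-(benzyloxy)-2-[2-(benzyloxy)-4,5-dimethoxyphenyl]-5-hydroxy-8-methoxy-4H-chromen-4-one
Conditions: KOH (2 M aq., 3 equiv), MeOH–THF, 50 °C; then 1 M HCl
Reagents that add atoms: none
Why: Base-mediated cleavage of the aryl sulfonate by attack at sulfur, helped by the carbonyl-chelated 5-phenoxide as leaving group, with benzyl and methyl ethers inert.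

**Step 12**
Reactants: 20 7-(benzyloxy)-2-[2-(benzyloxy)-4,5-dimethoxyphenyl]-5-hydroxy-8-methoxy-4H-chromen-4-one
Product: 21 5,7-dihydroxy-2-(2-hydroxy-4,5-dimethoxyphenyl)-8-methoxy-4H-chromen-4-one
Conditions: H2 (1 atm), Pd/C (10%), EtOAc–MeOH, rt
Reagents that add atoms: none
Why: Catalytic hydrogenolysis of both benzyl ethers over Pd/C, under which the conjugated C2=C3 bond of a flavone is not expected to be reduced at atmospheric pressure and room temperature.

**Compound list**

1 | 2,4-dihydroxy-5-methoxybenzaldehyde | COc1cc(C=O)c(O)cc1O | starting material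
2 | 4-(benzyloxy)-2-hydroxy-5-methoxybenzaldehyde | COc1cc(C=O)c(O)cc1OCc1ccccc1 | intermediate
3 | 5-(benzyloxy)-2-formyl-4-methoxyphenyl 4-methylbenzenesulfonate | COc1cc(C=O)c(OS(=O)(=O)c2ccc(C)cc2)cc1OCc1ccccc1 | intermediate
4 | 4-(benzyloxy)-5-methoxy-2-(tosyloxy)phenyl formate | COc1cc(OC=O)c(OS(=O)(=O)c2ccc(C)cc2)cc1OCc1ccccc1 | intermediate
5 | 5-(benzyloxy)-2-hydroxy-4-methoxyphenyl 4-methylbenzenesulfonate | COc1cc(O)c(OS(=O)(=O)c2ccc(C)cc2)cc1OCc1ccccc1 | intermediate
6 | 5-(benzyloxy)-3-bromo-2-hydroxy-4-methoxyphenyl 4-methylbenzenesulfonate | COc1c(Br)c(O)c(OS(=O)(=O)c2ccc(C)cc2)cc1OCc1ccccc1 | intermediate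
7 | 5-(benzyloxy)-3-bromo-4-methoxy-2-[(trimethylsilyl)oxy]phenyl 4-methylbenzenesulfonate | COc1c(Br)c(O[Si](C)(C)C)c(OS(=O)(=O)c2ccc(C)cc2)cc1OCc1ccccc1 | intermediate
8 | lithium 4-(benzyloxy)-3-methoxy-6-(tosyloxy)-2-(trimethylsilyl)phenolate | [Li+].COc1c([Si](C)(C)C)c([O-])c(OS(=O)(=O)c2ccc(C)cc2)cc1OCc1ccccc1 | intermediate
9 | 4-(benzyloxy)-3-methoxy-6-(tosyloxy)-2-(trimethylsilyl)phenyl trifluoromethanesulfonate | COc1c([Si](C)(C)C)c(OS(=O)(=O)C(F)(F)F)c(OS(=O)(=O)c2ccc(C)cc2)cc1OCc1ccccc1 | intermediate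
10 | 2-hydroxy-4,5-dimethoxybenzaldehyde | COc1cc(O)c(C=O)cc1OC | starting material
11 | 2-(benzyloxy)-4,5-dimethoxybenzaldehyde | COc1cc(OCc2ccccc2)c(C=O)cc1OC | intermediate
12 | 1-(benzyloxy)-2-(2,2-dibromoethenyl)-4,5-dimethoxybenzene | COc1cc(OCc2ccccc2)c(C=C(Br)Br)cc1OC | intermediate
13 | lithium [2-(benzyloxy)-4,5-dimethoxyphenyl]acetylide | [Li]C#Cc1cc(OC)c(OC)cc1OCc1ccccc1 | intermediate
14 | 3-[2-(benzyloxy)-4,5-dimethoxyphenyl]prop-2-ynoic acid | OC(=O)C#Cc1cc(OC)c(OC)cc1OCc1ccccc1 | intermediate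
15 | caesium 3-[2-(benzyloxy)-4,5-dimethoxyphenyl]prop-2-ynoate | [Cs+].[O-]C(=O)C#Cc1cc(OC)c(OC)cc1OCc1ccccc1 | intermediate
16 | 4-(benzyloxy)-3-methoxy-6-(tosyloxy)benzyne (1,2-didehydrobenzene; the triple bond joins the future C4a and C8a) | COC1=C(OCc2ccccc2)C=C(OS(=O)(=O)c2ccc(C)cc2)C#C1 | intermediate
17 | 1-[4-(benzyloxy)-2-hydroxy-3-methoxy-6-(tosyloxy)phenyl]-3-[2-(benzyloxy)-4,5-dimethoxyphenyl]prop-2-yn-1-one | COc1cc(OCc2ccccc2)c(C#CC(=O)c2c(OS(=O)(=O)c3ccc(C)cc3)cc(OCc3ccccc3)c(OC)c2O)cc1OC | intermediate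
18 | (E)-1-[4-(benzyloxy)-2-hydroxy-3-methoxy-6-(tosyloxy)phenyl]-3-[2-(benzyloxy)-4,5-dimethoxyphenyl]-3-(diethylamino)prop-2-en-1-one | CCN(CC)/C(=C/C(=O)c1c(OS(=O)(=O)c2ccc(C)cc2)cc(OCc2ccccc2)c(OC)c1O)c1cc(OC)c(OC)cc1OCc1ccccc1 | intermediate
19 | 7-(benzyloxy)-2-[2-(benzyloxy)-4,5-dimethoxyphenyl]-8-methoxy-4-oxo-4H-chromen-5-yl 4-methylbenzenesulfonate | COc1cc(OCc2ccccc2)c(-c2cc(=O)c3c(OS(=O)(=O)c4ccc(C)cc4)cc(OCc4ccccc4)c(OC)c3o2)cc1OC | intermediate
20 | 7-(benzyloxy)-2-[2-(benzyloxy)-4,5-dimethoxyphenyl]-5-hydroxy-8-methoxy-4H-chromen-4-one | COc1cc(OCc2ccccc2)c(-c2cc(=O)c3c(O)cc(OCc4ccccc4)c(OC)c3o2)cc1OC | intermediate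
21 | 5,7-dihydroxy-2-(2-hydroxy-4,5-dimethoxyphenyl)-8-methoxy-4H-chromen-4-one | COc1cc(O)c(-c2cc(=O)c3c(O)cc(O)c(OC)c3o2)cc1OC | target

**Step count**

Total: 12 steps. Longest linear sequence: 9 steps (steps 1–5, then 9–12).

**Steps most likely to fail**

1. Step 9. The carboxylate may add to C4a instead of C8a, because the C8 methoxy group polarises the aryne in the opposite sense to the tosylate. The aryl anion may also be protonated or expel tosylate before the acyl shift, and the propiolate may lose CO2. The fallback builds ring C without an aryne and introduces the C8 oxygen last; it sets out from aldehyde 11 and returns to the route at 20. 2,4,6-Trihydroxyacetophenone would be benzylated at the non-chelated 4-OH (BnBr, K2CO3, acetone) to give 1-[4-(benzyloxy)-2,6-dihydroxyphenyl]ethanone F1. Claisen–Schmidt condensation of this ketone with 11 (KOH, EtOH) should give (E)-1-[4-(benzyloxy)-2,6-dihydroxyphenyl]-3-[2-(benzyloxy)-4,5-dimethoxyphenyl]prop-2-en-1-one F2. Oxidative cyclisation (I2 cat., DMSO, 130 °C; either ortho hydroxyl leads to the same product) should give 7-(benzyloxy)-2-[2-(benzyloxy)-4,5-dimethoxyphenyl]-5-hydroxy-4H-chromen-4-one F3. Elbs persulfate oxidation (K2S2O8, aqueous KOH–pyridine) should attack para to the 5-phenoxide, at C8, to give potassium 7-(benzyloxy)-2-[2-(benzyloxy)-4,5-dimethoxyphenyl]-5-hydroxy-4-oxo-4H-chromen-8-yl sulfate F4, which dilute HCl should hydrolyse to 7-(benzyloxy)-2-[2-(benzyloxy)-4,5-dimethoxyphenyl]-5,8-dihydroxy-4H-chromen-4-one F5. Methylation of the free 8-OH in preference to the chelated 5-OH (MeI 1 equiv, K2CO3, acetone) should then give 20.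

2. Step 5. Butyllithium may attack the sulfonyl sulfur or the tosyl ring in competition with bromine–lithium exchange, or the silyl shift may stay incomplete. The fallback carries the C5 oxygen as a 4-methoxybenzyl ether through the organolithium step and introduces the tosylate afterwards; it sets out from 2 and returns to the route at 9. Alkylation of 2 (4-methoxybenzyl chloride, K2CO3, DMF) should give 4-(benzyloxy)-5-methoxy-2-[(4-methoxybenzyl)oxy]benzaldehyde F6. Baeyer–Villiger oxidation (mCPBA, CH2Cl2) should give 4-(benzyloxy)-5-methoxy-2-[(4-methoxybenzyl)oxy]phenyl formate F7, and methanolysis (K2CO3, MeOH) should give 4-(benzyloxy)-5-methoxy-2-[(4-methoxybenzyl)oxy]phenol F8. Bromination (NBS, MeCN, 0 °C) should give 4-(benzyloxy)-2-bromo-3-methoxy-6-[(4-methoxybenzyl)oxy]phenol F9. HMDS should convert this to [4-(benzyloxy)-2-bromo-3-methoxy-6-[(4-methoxybenzyl)oxy]phenoxy]trimethylsilane F10; n-BuLi at −100 °C should give lithium 4-(benzyloxy)-3-methoxy-6-[(4-methoxybenzyl)oxy]-2-(trimethylsilyl)phenolate F11; and Tf2O should give 4-(benzyloxy)-3-methoxy-6-[(4-methoxybenzyl)oxy]-2-(trimethylsilyl)phenyl trifluoromethanesulfonate F12. Oxidative cleavage of the 4-methoxybenzyl ether only (DDQ, CH2Cl2–pH 7 buffer) should give 4-(benzyloxy)-6-hydroxy-3-methoxy-2-(trimethylsilyl)phenyl trifluoromethanesulfonate F13, and tosylation (TsCl, Et3N, DMAP, CH2Cl2, 0 °C) should give 9.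

3. Step 11. Hydroxide or methoxide may open ring C at C2 of the fully etherified flavone, and the ring may reclose through the freed C5 phenoxide, moving the methoxy group from C8 to C6 (Wessely–Moser-type scrambling). The fallback reverses the order of the last two steps so that the base meets a flavone whose 7- and 2'-phenoxides deactivate the pyranone; it sets out from 19 and returns to the route at 21. Hydrogenolysis of 19 (H2, Pd/C, EtOAc–MeOH) should give 7-hydroxy-2-(2-hydroxy-4,5-dimethoxyphenyl)-8-methoxy-4-oxo-4H-chromen-5-yl 4-methylbenzenesulfonate F14. Cleavage of the sulfonate with KOH in H2O–THF (no methanol, so that no methyl sulfonate can alkylate the phenoxides), then acidification, should give 21.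

**Further compounds**

F1 | step 9 | 1-[4-(benzyloxy)-2,6-dihydroxyphenyl]ethanone | CC(=O)c1c(O)cc(OCc2ccccc2)cc1O
F2 | step 9 | (E)-1-[4-(benzyloxy)-2,6-dihydroxyphenyl]-3-[2-(benzyloxy)-4,5-dimethoxyphenyl]prop-2-en-1-one | COc1cc(OCc2ccccc2)c(/C=C/C(=O)c2c(O)cc(OCc3ccccc3)cc2O)cc1OC
F3 | step 9 | 7-(benzyloxy)-2-[2-(benzyloxy)-4,5-dimethoxyphenyl]-5-hydroxy-4H-chromen-4-one | COc1cc(OCc2ccccc2)c(-c2cc(=O)c3c(O)cc(OCc4ccccc4)cc3o2)cc1OC
F4 | step 9 | potassium 7-(benzyloxy)-2-[2-(benzyloxy)-4,5-dimethoxyphenyl]-5-hydroxy-4-oxo-4H-chromen-8-yl sulfate | [K+].COc1cc(OCc2ccccc2)c(-c2cc(=O)c3c(O)cc(OCc4ccccc4)c(OS(=O)(=O)[O-])c3o2)cc1OC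
F5 | step 9 | 7-(benzyloxy)-2-[2-(benzyloxy)-4,5-dimethoxyphenyl]-5,8-dihydroxy-4H-chromen-4-one | COc1cc(OCc2ccccc2)c(-c2cc(=O)c3c(O)cc(OCc4ccccc4)c(O)c3o2)cc1OC
F6 | step 5 | 4-(benzyloxy)-5-methoxy-2-[(4-methoxybenzyl)oxy]benzaldehyde | COc1ccc(COc2cc(OCc3ccccc3)c(OC)cc2C=O)cc1
F7 | step 5 | 4-(benzyloxy)-5-methoxy-2-[(4-methoxybenzyl)oxy]phenyl formate | COc1ccc(COc2cc(OCc3ccccc3)c(OC)cc2OC=O)cc1
F8 | step 5 | 4-(benzyloxy)-5-methoxy-2-[(4-methoxybenzyl)oxy]phenol | COc1ccc(COc2cc(OCc3ccccc3)c(OC)cc2O)cc1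
F9 | step 5 | 4-(benzyloxy)-2-bromo-3-methoxy-6-[(4-methoxybenzyl)oxy]phenol | COc1ccc(COc2cc(OCc3ccccc3)c(OC)c(Br)c2O)cc1
F10 | step 5 | [4-(benzyloxy)-2-bromo-3-methoxy-6-[(4-methoxybenzyl)oxy]phenoxy]trimethylsilane | COc1ccc(COc2cc(OCc3ccccc3)c(OC)c(Br)c2O[Si](C)(C)C)cc1
F11 | step 5 | lithium 4-(benzyloxy)-3-methoxy-6-[(4-methoxybenzyl)oxy]-2-(trimethylsilyl)phenolate | [Li+].COc1ccc(COc2cc(OCc3ccccc3)c(OC)c([Si](C)(C)C)c2[O-])cc1
F12 | step 5 | 4-(benzyloxy)-3-methoxy-6-[(4-methoxybenzyl)oxy]-2-(trimethylsilyl)phenyl trifluoromethanesulfonate | COc1ccc(COc2cc(OCc3ccccc3)c(OC)c([Si](C)(C)C)c2OS(=O)(=O)C(F)(F)F)cc1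
F13 | step 5 | 4-(benzyloxy)-6-hydroxy-3-methoxy-2-(trimethylsilyl)phenyl trifluoromethanesulfonate | COc1c([Si](C)(C)C)c(OS(=O)(=O)C(F)(F)F)c(O)cc1OCc1ccccc1
F14 | step 11 | 7-hydroxy-2-(2-hydroxy-4,5-dimethoxyphenyl)-8-methoxy-4-oxo-4H-chromen-5-yl 4-methylbenzenesulfonate | COc1cc(O)c(-c2cc(=O)c3c(OS(=O)(=O)c4ccc(C)cc4)cc(O)c(OC)c3o2)cc1OC
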